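## Retrosynthetic overview

1. Target 19 ⇒ aromatic 2-benzopyrylium salt 15. One enantioselective acyloxylative dearomatisation forms the C7–O(butanoyl) bond and the C7 stereocentre; the 5,6-methylenedioxy bridge then leaves as formaldehyde, giving the C6 ketone and the free 5-OH.
2. 15 ⇒ bromo enol ether 11. C1 comes from DMF on the C8a aryllithium; acid unmasks the C3 ketone and the 8-OH and closes the pyrylium ring.
3. 11 ⇒ aldehyde 7 + 2,3-dihydrofuran (8). The C3–C4 bond is made by adding 5-lithio-2,3-dihydrofuran; the alkoxide is methylated in the flask to give the 4-OMe.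
4. 7 ⇒ sesamol (1). Methyl, bromine and formyl are placed by three regiodefined metalation/halogenation events.
5. Ring order: ring A (benzene) is bought, ring B (pyran) is closed in step 6, ring A is dearomatised in step 7.

Assumption 1: isochromene numbering is used for the bicyclic compounds (C1, O2, C3, C4, C4a, C5–C8, C8a); the stereocentre of the target is C7 and is S.
Assumption 2: the sense of induction of the chiral iodoarene on this substrate class is not established; the route is written with the (R,R)-catalyst as the one that gives 7S, and the (S,S)-antipode replaces it with no other change if the first run shows the opposite sense.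

## Route

Step 1
Reactants: 1 sesamol (1,3-benzodioxol-5-ol)
Product: 2 5-(methoxymethoxy)-1,3-benzodioxole
Conditions: MOMCl (1.3 equiv), i-Pr2NEt (1.5 equiv), CH2Cl2, 0 → 23 °C
Reagents that add atoms: chloromethyl methyl ether COCCl
Why: Williamson-type O-alkylation of the phenol gives the MOM ether, which is the ortho-director for step 2 and is cleaved by the acid of step 6.

Step 2
Reactants: 2 5-(methoxymethoxy)-1,3-benzodioxole
Product: 4 5-(methoxymethoxy)-4-methyl-1,3-benzodioxole, via aryllithium 3 (not isolated)
Conditions: n-BuLi (1.2 equiv), THF, −78 → 0 °C, 1 h; MeI (1.5 equiv), −78 → 23 °C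
Reagents that add atoms: iodomethane CI
Why: Directed ortho-metalation takes the hydrogen flanked by the OMOM group and the dioxole oxygen, the most acidic and doubly coordinated site, so methylation is regiospecific.

Step 3
Reactants: 4 5-(methoxymethoxy)-4-methyl-1,3-benzodioxole
Product: 5 6-bromo-5-(methoxymethoxy)-4-methyl-1,3-benzodioxole
Conditions: NBS (1.05 equiv), MeCN, 0 °C, dark
Reagents that add atoms: N-bromosuccinimide O=C1CCC(=O)N1Br
Why: Electrophilic aromatic bromination goes to the position ortho to OMOM and para to a dioxole oxygen (the other free position is activated by one oxygen only); the bromine blocks this carbon and later becomes C1.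

Step 4
Reactants: 5 6-bromo-5-(methoxymethoxy)-4-methyl-1,3-benzodioxole
Product: 7 5-bromo-6-(methoxymethoxy)-7-methyl-1,3-benzodioxole-4-carbaldehyde, via aryllithium 6 (not isolated)
Conditions: LiN(i-Pr)2 (1.2 equiv), THF, −78 °C, 45 min; DMF (3 equiv), −78 → 0 °C; aq NH4Cl
Reagents that add atoms: N,N-dimethylformamide CN(C)C=O
Why: Directed ortho-metalation with a lithium amide (deprotonation, not halogen–lithium exchange) removes the only ring hydrogen, which sits between Br and the dioxole oxygen, and Bouveault formylation gives the aldehyde carbon that becomes C4.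

Step 5
Reactants: 7 5-bromo-6-(methoxymethoxy)-7-methyl-1,3-benzodioxole-4-carbaldehyde; 8 2,3-dihydrofuran
Product: 11 5-bromo-4-[(4,5-dihydrofuran-2-yl)(methoxy)methyl]-6-(methoxymethoxy)-7-methyl-1,3-benzodioxole (racemic), via lithiated dihydrofuran 9 (not isolated), via lithium alkoxide 10 (not isolated)
Conditions: 8 (1.7 equiv), t-BuLi (1.5 equiv), THF, −78 → 0 °C, 30 min; 7 (1.0 equiv), −78 °C; MeI (5 equiv), DMPU, −78 → 23 °C; Et3N-buffered work-up
Reagents that add atoms: 2,3-dihydrofuran (compound 8) C1CC=CO1; iodomethane CI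
Why: 1,2-Addition of the α-alkoxyvinyllithium (a 4-hydroxybutanoyl anion equivalent) to the aldehyde outruns Br–Li exchange at −78 °C, and Williamson O-methylation of the alkoxide installs the 4-OMe; the new benzylic stereocentre is racemic and is erased when C4 becomes sp2 in step 6.

Step 6
Reactants: 11 5-bromo-4-[(4,5-dihydrofuran-2-yl)(methoxy)methyl]-6-(methoxymethoxy)-7-methyl-1,3-benzodioxole
Product: 15 8-hydroxy-3-(3-hydroxypropyl)-4-methoxy-7-methyl-5,6-methylenedioxy-2-benzopyrylium tetrafluoroborate, via aryllithium 12 (not isolated), via enol-ether aldehyde 13 (not isolated), via keto-aldehyde 14 (not isolated)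
Conditions: t-BuLi (2.1 equiv), THF, −78 °C; DMF, −78 → 0 °C; aq NH4Cl; then 48% aq HBF4, MeCN, 0 → 23 °C; Et2O precipitation
Reagents that add atoms: N,N-dimethylformamide CN(C)C=O; water O; tetrafluoroboric acid [H+].F[B-](F)(F)F
Why: Halogen–lithium exchange and Bouveault formylation install C1, acid then hydrolyses the enol ether (C3 ketone and free primary alcohol) and the MOM ether, and the 1,5-dicarbonyl 14 cyclodehydrates to the aromatic 2-benzopyrylium salt (classical pyrylium synthesis), which precipitates while the aryl-type 4-OMe and the methylenedioxy group stay intact.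

Step 7
Reactants: 15 8-hydroxy-3-(3-hydroxypropyl)-4-methoxy-7-methyl-5,6-methylenedioxy-2-benzopyrylium tetrafluoroborate; 16 butanoic acid
Product: 19 (7S)-5-hydroxy-3-(3-hydroxypropyl)-4-methoxy-7-methyl-6,8-dioxo-7,8-dihydro-6H-isochromen-7-yl butanoate, via pyrylium cation 17 (not isolated), via hemiacetal 18 (not isolated)
Conditions: (R,R)-2-iodo-1,3-bis[1-(mesitylcarbamoyl)ethoxy]benzene (15 mol %), dried mCPBA (1.2 equiv, slow addition), butanoic acid (20 equiv), CH2Cl2, −20 °C; Na2S2O3, then aq NaHCO3 (pH 7–8), 23 °C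
Reagents that add atoms: butanoic acid (compound 16) CCCC(=O)O
Why: Proposed new method: the chiral aryl-λ3-iodane bis(butanoate) formed in the flask (trivalent iodine) exchanges a carboxylate for the acidic 8-OH of 15 and transfers butanoate to C7, the ortho carbon whose attack keeps the pyrylium ring conjugated to the O6 donor (attack at C5 would isolate it), with reductive loss of the iodoarene while the C2-symmetric lactamide arms shield one face so that the quaternary stereocentre is set here as 7S; cation 17 is a pyrylium O-alkylated by a formaldehyde acetal and collapses with water through hemiacetal 18 to 19 with loss of CH2O; the closest known reaction types are the Wessely acyloxylation of 2-benzopyrylium salts to 7-acyloxy-azaphilones with Pb(OAc)4 and iodoarene-catalysed enantioselective oxidative dearomatisation (spirolactonisation) of phenols, and because no free 7-OH is ever formed the primary alcohol needs no protection.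

## Compound list

1 | sesamol (1,3-benzodioxol-5-ol) | Oc1ccc2OCOc2c1 | starting material
2 | 5-(methoxymethoxy)-1,3-benzodioxole | COCOc1ccc2OCOc2c1 | intermediate
3 | [5-(methoxymethoxy)-1,3-benzodioxol-4-yl]lithium (not isolated) | [Li]c1c(OCOC)ccc2OCOc12 | intermediate
4 | 5-(methoxymethoxy)-4-methyl-1,3-benzodioxole | Cc1c(OCOC)ccc2OCOc12 | intermediate
5 | 6-bromo-5-(methoxymethoxy)-4-methyl-1,3-benzodioxole | Cc1c(OCOC)c(Br)cc2OCOc12 | intermediate
6 | [5-bromo-6-(methoxymethoxy)-7-methyl-1,3-benzodioxol-4-yl]lithium (not isolated) | [Li]c1c(Br)c(OCOC)c(C)c2OCOc12 | intermediate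
7 | 5-bromo-6-(methoxymethoxy)-7-methyl-1,3-benzodioxole-4-carbaldehyde | O=Cc1c(Br)c(OCOC)c(C)c2OCOc12 | intermediate
8 | 2,3-dihydrofuran | C1CC=CO1 | starting material
9 | (4,5-dihydrofuran-2-yl)lithium (not isolated) | [Li]C1=CCCO1 | intermediate
10 | lithium [5-bromo-6-(methoxymethoxy)-7-methyl-1,3-benzodioxol-4-yl](4,5-dihydrofuran-2-yl)methanolate, racemic (not isolated) | [Li]OC(C1=CCCO1)c1c(Br)c(OCOC)c(C)c2OCOc12 | intermediate
11 | 5-bromo-4-[(4,5-dihydrofuran-2-yl)(methoxy)methyl]-6-(methoxymethoxy)-7-methyl-1,3-benzodioxole, racemic | COC(C1=CCCO1)c1c(Br)c(OCOC)c(C)c2OCOc12 | intermediate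
12 | [4-[(4,5-dihydrofuran-2-yl)(methoxy)methyl]-6-(methoxymethoxy)-7-methyl-1,3-benzodioxol-5-yl]lithium, racemic (not isolated) | COC(C1=CCCO1)c1c([Li])c(OCOC)c(C)c2OCOc12 | intermediate
13 | 4-[(4,5-dihydrofuran-2-yl)(methoxy)methyl]-6-(methoxymethoxy)-7-methyl-1,3-benzodioxole-5-carbaldehyde, racemic (not isolated) | COC(C1=CCCO1)c1c(C=O)c(OCOC)c(C)c2OCOc12 | intermediate
14 | 6-hydroxy-4-(5-hydroxy-1-methoxy-2-oxopentyl)-7-methyl-1,3-benzodioxole-5-carbaldehyde, racemic (not isolated) | COC(C(=O)CCCO)c1c(C=O)c(O)c(C)c2OCOc12 | intermediate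
15 | 8-hydroxy-3-(3-hydroxypropyl)-4-methoxy-7-methyl-5,6-methylenedioxy-2-benzopyrylium tetrafluoroborate | COc1c(CCCO)[o+]cc2c(O)c(C)c3OCOc3c12.F[B-](F)(F)F | intermediate
16 | butanoic acid | CCCC(=O)O | starting material
17 | 7-butanoyloxy-3-(3-hydroxypropyl)-4-methoxy-7-methyl-5,6-methylenedioxy-8-oxo-7,8-dihydro-2-benzopyrylium tetrafluoroborate; C7 arranged as in 19 (descriptor here is 7R because C8 outranks C6 in this cation) (not isolated) | CCCC(=O)O[C@@]1(C)C(=O)c2c[o+]c(CCCO)c(OC)c2C2=C1OCO2.F[B-](F)(F)F | intermediate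
18 | (7S)-3-(3-hydroxypropyl)-5-(hydroxymethoxy)-4-methoxy-7-methyl-6,8-dioxo-7,8-dihydro-6H-isochromen-7-yl butanoate (not isolated) | CCCC(=O)O[C@@]1(C)C(=O)C2=COC(CCCO)=C(OC)C2=C(OCO)C1=O | intermediate
19 | (7S)-5-hydroxy-3-(3-hydroxypropyl)-4-methoxy-7-methyl-6,8-dioxo-7,8-dihydro-6H-isochromen-7-yl butanoate | CCCC(=O)O[C@@]1(C)C(=O)C2=COC(CCCO)=C(OC)C2=C(O)C1=O | target

## Step count and risks

Total steps: 7. Longest linear sequence: 7 (2,3-dihydrofuran and butanoic acid enter as bought).

**Step 7 (most likely to fail).** The risks are carboxylate transfer to C5 or C1 instead of C7, low or reversed enantioselectivity, over-oxidation of 19, and a 5-O-CH2-O-butanoyl ether that survives work-up. The fallback replaces carboxylate transfer at iodine by copper–dioxygen ortho-hydroxylation followed by acylation. It sets out from 15: aqueous NaHCO3 opens the pyrylium to keto-aldehyde 14, whose salicylaldehyde-type phenolate is hydroxylated at C7 with [Cu(MeCN)4]PF6, sparteine (enantiomer giving the 7S alcohol F1) and O2 (i-Pr2NEt, 4-dimethylaminopyridine, CH2Cl2, −10 °C). Phosphate buffer then closes the pyran and expels formaldehyde to give (7S)-5,7-dihydroxy-3-(3-hydroxypropyl)-4-methoxy-7-methyl-6H-isochromene-6,8(7H)-dione F1. The required C7 arrangement is named R in 5-unsubstituted azaphilones and S here, because O5 raises C6 above C8; the sense is to be confirmed by ECD. Butanoic anhydride, 4-dimethylaminopyridine and Et3N esterify all three hydroxyls to the tris-butanoate F2. Immobilised Candida antarctica lipase B in pH 7 buffer/MTBE hydrolyses the primary and the enol butanoates but not the hindered tertiary one, and the route is rejoined at 19.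

**Step 6.** The risks are a hindered aryllithium that formylates poorly and decomposition in the acid cascade. The fallback moves the C1 introduction from an aryllithium to an electrophilic aromatic formylation on the free phenol. It sets out from 11: Pd(OAc)2/PPh3 with HCO2Na in DMF at 80 °C removes the bromine to give 4-[(4,5-dihydrofuran-2-yl)(methoxy)methyl]-6-(methoxymethoxy)-7-methyl-1,3-benzodioxole F3. Dilute HCl in THF hydrolyses the enol ether and the MOM ether to 5-hydroxy-1-(6-hydroxy-7-methyl-1,3-benzodioxol-4-yl)-1-methoxypentan-2-one F4. HC(OEt)3 with HBF4·OEt2 then formylates the position ortho to the phenol and para to the dioxole oxygen and closes the ring in the same flask (the classical orthoformate benzopyrylium synthesis), and the route is rejoined at 15.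

**Step 5.** The risks are sluggish O-methylation of the hindered lithium alkoxide, Br–Li exchange by the vinyllithium, and acid-lability of 11. The fallback builds the dihydrofuran by cycloisomerisation instead of bringing it in as a carbanion. It sets out from 7: the lithium acetylide of tert-butyl(but-3-yn-1-yloxy)dimethylsilane (n-BuLi, THF, −78 °C) adds to the aldehyde and MeI/DMPU methylates the propargylic alkoxide to give tert-butyl({5-[5-bromo-6-(methoxymethoxy)-7-methyl-1,3-benzodioxol-4-yl]-5-methoxypent-3-yn-1-yl}oxy)dimethylsilane F5. Bu4NF frees the alcohol 5-[5-bromo-6-(methoxymethoxy)-7-methyl-1,3-benzodioxol-4-yl]-5-methoxypent-3-yn-1-ol F6. AuCl(PPh3)/AgOTf (2 mol %, CH2Cl2, 23 °C, Et3N quench) effects 5-endo-dig hydroalkoxylation of the homopropargylic alcohol, and the route is rejoined at 11.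

## Further compounds

F1 | step 7 | (7S)-5,7-dihydroxy-3-(3-hydroxypropyl)-4-methoxy-7-methyl-6H-isochromene-6,8(7H)-dione | O[C@@]1(C)C(=O)C2=COC(CCCO)=C(OC)C2=C(O)C1=O
F2 | step 7 | (7S)-5,7-bis(butanoyloxy)-3-[3-(butanoyloxy)propyl]-4-methoxy-7-methyl-6H-isochromene-6,8(7H)-dione | CCCC(=O)O[C@@]1(C)C(=O)C2=COC(CCCOC(=O)CCC)=C(OC)C2=C(OC(=O)CCC)C1=O
F3 | step 6 | 4-[(4,5-dihydrofuran-2-yl)(methoxy)methyl]-6-(methoxymethoxy)-7-methyl-1,3-benzodioxole, racemic | COC(C1=CCCO1)c1cc(OCOC)c(C)c2OCOc12
F4 | step 6 | 5-hydroxy-1-(6-hydroxy-7-methyl-1,3-benzodioxol-4-yl)-1-methoxypentan-2-one, racemic | COC(C(=O)CCCO)c1cc(O)c(C)c2OCOc12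
F5 | step 5 | tert-butyl({5-[5-bromo-6-(methoxymethoxy)-7-methyl-1,3-benzodioxol-4-yl]-5-methoxypent-3-yn-1-yl}oxy)dimethylsilane, racemic | COC(C#CCCO[Si](C)(C)C(C)(C)C)c1c(Br)c(OCOC)c(C)c2OCOc12
F6 | step 5 | 5-[5-bromo-6-(methoxymethoxy)-7-methyl-1,3-benzodioxol-4-yl]-5-methoxypent-3-yn-1-ol, racemic | COC(C#CCCO)c1c(Br)c(OCOC)c(C)c2OCOc12
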